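At 12 h, when west is read, the incoming ligand, the limiting reagent at 1.00 equiv, must be accounted for, so the reckoning is a balance of that ligand.

in all of them: starting complex 0.10 M

|  | incoming ligand | leaving ligand | remark | time |
|---|---|---|---|---|
| beta | 0.59 equiv | 5 equiv | run made earlier |  |
| epsilon | 2.8 equiv | 5 equiv | run made earlier |  |
| west | 1.00 equiv | 5.00 equiv |  | 12 h |
| south | 4.00 equiv | 5.00 equiv |  | 12 h |

- beta (time / h: complex with two exchanged / %): 1.50: 5.3; 4.00: 10.8; 8.00: 13.0; 12.0: 11.2
- epsilon (time / h: complex with two exchanged / %): 1.00: 22.9; 2.00: 26.5; 5.00: 17.7; 12.0: 11.6

(readings scatter by 1 percentage point)

- which of these holds the largest part of the starting complex at the end of west (complex with four exchanged / complex with one exchanged / starting complex / complex with two exchanged / complex with three exchanged)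
- which of these holds the largest part of the starting complex at the end of south (complex with four exchanged / complex with one exchanged / starting complex / complex with two exchanged / complex with three exchanged)
- final complex with two exchanged in west, as a percentage of the starting complex charged

- the numbers in the tables scatter with a standard deviation of 1 percentage point
- a reading or a percentage of leaving ligand counts all its forms, free or not

With the main steps alone, two ligands make one complex with two exchanged, so west could hold 0.500 of the complex charged in that form. The beta run reads 11.2% at 12.0 h, where its charge could give 0.295. This gives the ligand yield, the percentage of the complex charged found as complex with two exchanged at 12 h per equivalent of incoming ligand charged: 19.0% in beta. So 38.0% of beta's ligand sits in that complex.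

Adding the onward exchange changes the number. The epsilon run reads 26.5% at 2.00 h but a lower 11.6% at 12.0 h, and its ligand yield is 4.14%, far below beta's. West is therefore reckoned from beta, whose charge lies closer to west's than epsilon's does.

The rest of the flask enters unread: 62.0% of beta's ligand lies elsewhere, and the yield carries that loss without naming it. This reckoning therefore puts west at about 19.0%, a figure read from beta that carries its scatter, perhaps slightly lower, since west is charged with more ligand than beta. This reckoning gives no figure for the largest holder in west. South, charged beyond epsilon, should lie past the two-exchanged stage.

The forecast gave starting complex for west, complex with four exchanged for south and 17%, with the words “Starting complex narrowly leads one-exchanged”.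

West ends with 17.1% of complex with two exchanged, ahead of 11.4% of unbound starting complex, and south ends with 76.6% of complex with four exchanged.

    starting complex + incoming ligand → leaving ligand + complex with one exchanged (k = 0.180 M⁻¹ min⁻¹)
    complex with one exchanged + incoming ligand → leaving ligand + complex with two exchanged (k = 0.200 M⁻¹ min⁻¹)
    complex with two exchanged + incoming ligand → leaving ligand + complex with three exchanged (k = 0.0650 M⁻¹ min⁻¹)
    complex with one exchanged → decomposed reagent (k = 0.00530 min⁻¹)
    leaving ligand + starting complex ⇌ idle adduct, settled at all times (K = 5.30 M⁻¹)
    complex with three exchanged + incoming ligand → leaving ligand + complex with four exchanged (k = 0.0680 M⁻¹ min⁻¹)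

West's ligand yield comes out 1.9 percentage points below beta's, and 34.2% of west's ligand sits in complex with two exchanged. The same reckoning on a neighbour of west charged with 0.250 equiv of incoming ligand gives 4.75%. That flask holds 3.45% of complex with two exchanged at 12 h, a ligand yield of 13.8%, with 23.0% of starting complex still unbound and 2.1% of its incoming ligand left.

The runs come from a simulation with made-up constants.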